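Read the plateau on Saturday's run before you charge anything.

| setting | Thursday's | Saturday's | epsilon | alpha | theta | gamma |
|---|---|---|---|---|---|---|
| starting material | 0.16 M | 1.6 M | 1.2 M | 0.20 M | 2.5 M | 0.59 M |
| coupling partner | 0.413 M | 0.413 M | 0.413 M | 0.413 M | 0.413 M | 0.413 M |
| temperature | 10 °C | 25 °C | 25 °C | 25 °C | 25 °C | 25 °C |
| remark | run made earlier | run made earlier |  |  |  |  |
| time |  |  | 12 min | 12 min | 12 min | 12 min |

| run | time / min | target / % | starting material / % |
|---|---|---|---|
| Thursday's | 2.00 | 5.6 | 93.1 |
| Thursday's | 4.00 | 11.1 | 87.4 |
| Thursday's | 8.00 | 19.9 | 76.6 |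
| Thursday's | 12.0 | 27.9 | 67.5 |
| Thursday's | 15.0 | 32.6 | 62.1 |
| Saturday's | 1.50 | 11.2 | 77.2 |
| Saturday's | 3.00 | 15.8 | 65.6 |
| Saturday's | 5.00 | 19.1 | 55.0 |
| Saturday's | 6.00 | 19.7 | 51.3 |
| Saturday's | 8.00 | 20.0 | 45.8 |

(standard deviation of a reading: 0.3 percentage points)

* all flasks from highest to lowest amount of target, in percent of the starting material charged, at 12 min (epsilon / alpha / theta / gamma)
* the amount of target, in percent of the starting material charged of the flask you put first, at 12 min
* the amount of target, in percent of the starting material charged of the flask you put last, at 12 min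

- a reading or a percentage of target counts all its forms, free or not
- a reading of starting material is of its free form alone

On Saturday's run, target stands at 19.7% after 6.00 min and 20.0% after 8.00 min, a step of 0.3 percentage points against a scatter of 0.3 points, while 45.8% of the starting material is still free. That reading is 0.320 M of target from 0.413 M of coupling partner, the limiting reagent by charge there, with less partner than the 1.6 M of starting material. So take Y = 0.775, the plateau target per unit of partner charged. My estimated ceiling at 25 °C, in percent of the starting material charged, is then Y, read from this one run, times the partner concentration over the starting material concentration.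

Now turn the settings by hand. Raise starting material with partner held, and the ceiling falls as one over the charge: 26.7% for epsilon, 12.8% for theta and 54.2% for gamma. For alpha it is 160%, above the whole charge, so this ceiling puts no useful bound on alpha's figure. Add time, and Saturday's run, once at its plateau, gains only the step read above. Add partner, and the ceiling rises in step. Cool, and you probably lose speed: Thursday's run at 10 °C makes 5.6% in 2.00 min, slower than Saturday's 11.2% in 1.50 min at 25 °C, though these two runs differ in starting material as well.

My ceiling for theta is 12.8%. The forecast has 12.5% (11% to 14%) there and 60% (54% to 66%) for alpha, in the order alpha > gamma > epsilon > theta, reading Saturday's plateau to mean “about a fifth of the partner is lost or unproductive”.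

The flasks give alpha > gamma > epsilon > theta, with 55.6% for alpha and 14.5% for theta, so the order and both values hold within the tolerance.

    starting material + coupling partner ⇌ target (K = 11.4 M⁻¹, k = 0.00466 M⁻¹ s⁻¹, Ea = 63.0 kJ mol⁻¹, ΔH = −78.0 kJ mol⁻¹)
    starting material + coupling partner ⇌ isomer of the product (K = 16.0 M⁻¹, k = 2.89 × 10⁻⁴ M⁻¹ s⁻¹, Ea = 60.0 kJ mol⁻¹, ΔH = −26.0 kJ mol⁻¹)
    crystals ⇌ target, rate k3*(cs3 - [target]) while solid is left; crystals form when [target] > cs3 (solubility = 0.240 M, k = 0.0153 s⁻¹)
    2 starting material → homo dimer (k = 4.95 × 10⁻⁴ M⁻¹ s⁻¹, Ea = 56.0 kJ mol⁻¹)
    (constants at 25 °C)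

Theta stands 1.7 points above its ceiling, with 6.01% of its partner left, so Y reads 0.876 in theta. Put Saturday's Y on the same flask with 1.7 M of partner, and the ceiling is 52.7%. That flask gives 58.2% of target, all forms counted.

The runs were generated by integration for substances that don't exist, and the scatter is random.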